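**Retrosynthetic overview**

1. Ring B (C5–C6–C7–C8–C9–C10) and the γ-lactone come last: C6–C7 by SmI2 ketyl–olefin closure of a C6 aldehyde onto a C7=C11 enoate, then lactonisation. The chain C9–C8–C7 is put on C10 by Michael addition to acrolein and a Wittig reaction.
2. The bicyclo[2.2.2]octenone (rings C1–C2–C3=C4–C5–C10, C2–C3=C4–C5–C2′–C1′ and C1–C2–C1′–C2′–C5–C10) is made in one palladium-catalysed operation that forms C2–C1′ and C5–C10 from a monocyclic 2H-pyran carrying an allylic pivalate arm.
3. Enabling feature: O=C1–C2–C3=C4–C5 is a masked 1-oxatriene, so the C1 oxygen can be tied to C5 in a 2H-pyran (ring O–C1=C2–C3=C4–C5). In that ring C2 is an enol-ether carbon and the C5–O bond is allylic; both new bonds start at the two α-carbons of the C1 ketone (C2, C10) and end at allylic carbons (C1′ next to C3′=CH2, C5 next to C3=C4).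
4. The pyran comes from an (E)-dienone by photoisomerisation and oxa-6π closure, the dienone from Heck coupling of an enol triflate (from alkylated methyl acetoacetate) with ethyl vinyl ketone, and the ten-carbon arm from myrcene by 1,4-acetoxychlorination.
5. Order of ring formation: 2H-pyran (temporary) → the three rings of the bicyclo[2.2.2]octenone together → ring B → γ-lactone.

Key step: step 7

**Remarks**

- Locants used in the text (target numbering): C1 ketone; C2 bridgehead CH; C3=C4 (C4 bears CH3); C5 quaternary bridgehead; C6 OCH; C7 CH; C8, C9 CH2; C10 quaternary C–CH3; C11 CH(CH3); C12 lactone C=O; C1′ ring CH bearing the dienyl chain; C2′ ring CH2; C3′ the C(=CH2) carbon. Names of bicyclic intermediates use bicyclo[2.2.2]oct-5-en-2-one numbering (C1 = the bridgehead next to C=O).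
- Assumption: the 1,4-acetoxychlorination of myrcene is taken to follow the regiochemistry of 2-substituted butadienes such as isoprene (acetate on the CH2 next to the substituted diene carbon, chloride on the other CH2).
- Assumption: the sense of induction of the ligand in step 7 cannot be predicted with certainty; the route is written for the ligand enantiomer that is found to give 13.
- Geometric isomers at C4=C5 (steps 3–5) and at C1′=C3′ converge, because both elements are erased in steps 6 and 7.

**Route**

Step 1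
Reactants: 1 β-myrcene (7-methyl-3-methylideneocta-1,6-diene)
Product: 2 (2E)-4-chloro-2-(4-methylpent-3-en-1-yl)but-2-en-1-yl acetate
Conditions: Pd(OAc)2 (5 mol %), LiCl, LiOAc·2H2O, p-benzoquinone, AcOH–pentane, 25 °C
Reagents that add atoms: lithium chloride [Li+].[Cl-]; acetic acid CC(=O)O
Why: Palladium-catalysed 1,4-acetoxychlorination of the 1,3-diene: acetate attacks the CH2 of the substituted double bond of the palladium-bound diene, chloride opens the resulting π-allyl at its free CH2 end, the remote trisubstituted alkene should not react, and no stereocentre is formed.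

Step 2
Reactants: 2 (2E)-4-chloro-2-(4-methylpent-3-en-1-yl)but-2-en-1-yl acetate; 3 methyl acetoacetate
Product: 4 methyl (4E)-2-acetyl-5-(acetoxymethyl)-9-methyldeca-4,8-dienoate (racemic)
Conditions: NaH, THF–DMF, 0 °C; then 2, NaI (cat.), 23 °C
Reagents that add atoms: none
Why: Acetoacetic ester alkylation (SN2 of the soft sodium enolate at the primary allylic chloride, the allylic acetate being inert without palladium); the new stereocentre is racemic and is erased in step 3.

Step 3
Reactants: 4 methyl (4E)-2-acetyl-5-(acetoxymethyl)-9-methyldeca-4,8-dienoate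
Product: 5 methyl (2Z)-2-[(2E)-3-(acetoxymethyl)-7-methylocta-2,6-dien-1-yl]-3-[(trifluoromethylsulfonyl)oxy]but-2-enoate
Conditions: NaH, Et2O–CH2Cl2, 0 °C; Tf2O, −78 → 0 °C
Reagents that add atoms: trifluoromethanesulfonic anhydride O=S(=O)(OS(=O)(=O)C(F)(F)F)C(F)(F)F
Why: O-sulfonylation of the chelated sodium enolate of the β-keto ester gives the tetrasubstituted enol triflate, expected mainly as the (Z) isomer; the minor isomer can be carried along.

Step 4
Reactants: 5 methyl (2Z)-2-[(2E)-3-(acetoxymethyl)-7-methylocta-2,6-dien-1-yl]-3-[(trifluoromethylsulfonyl)oxy]but-2-enoate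
Product: 7 (2Z)-4-(pivaloyloxy)-3-[(2E)-7-methyl-3-[(pivaloyloxy)methyl]octa-2,6-dien-1-yl]but-2-en-2-yl trifluoromethanesulfonate, via diol triflate 6 (not isolated)
Conditions: (i-Bu)2AlH (5 equiv), CH2Cl2, −78 °C; aq. Rochelle salt; then t-BuCOCl, Et3N, DMAP (cat.), CH2Cl2, 0 → 23 °C
Reagents that add atoms: pivaloyl chloride CC(C)(C)C(Cl)=O
Why: Hydride reduction of the conjugated methyl ester to the allylic alcohol (the acetate is cleaved as well) leaves the vinyl triflate intact at −78 °C, and pivaloylation gives two hindered esters, one the later allylic leaving group and one a base-stable protecting group that resists acyl transfer to the enolate of step 8.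

Step 5
Reactants: 7 (2Z)-4-(pivaloyloxy)-3-[(2E)-7-methyl-3-[(pivaloyloxy)methyl]octa-2,6-dien-1-yl]but-2-en-2-yl trifluoromethanesulfonate; 8 ethyl vinyl ketone (pent-1-en-3-one)
Product: 9 (4E,6Z,9E)-6,14-dimethyl-7,10-bis[(pivaloyloxy)methyl]pentadeca-4,6,9,13-tetraen-3-one
Conditions: Pd(OAc)2 (5 mol %), n-Bu4NCl, NaHCO3, DMF, 40 °C
Reagents that add atoms: none
Why: Heck reaction of the vinyl triflate with the terminal enone under phosphine-free conditions (syn insertion, syn β-hydride elimination) gives the (E)-dienone, while the allylic pivalates, which ionise only slowly without phosphine, should stay in place.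

Step 6
Reactants: 9 (4E,6Z,9E)-6,14-dimethyl-7,10-bis[(pivaloyloxy)methyl]pentadeca-4,6,9,13-tetraen-3-one
Product: 11 [6-ethyl-3-methyl-2-[(2E)-7-methyl-3-[(pivaloyloxy)methyl]octa-2,6-dien-1-yl]-2H-pyran-2-yl]methyl pivalate (racemic), via (4Z)-dienone 10 (not isolated)
Conditions: hν (350 nm, Pyrex), degassed MeCN, 20 °C
Reagents that add atoms: none
Why: n→π* irradiation isomerises C2=C3 from E to Z and the (Z)-dienone closes thermally by oxa-6π electrocyclisation (as trans-β-ionone gives its α-pyran); the pyran no longer absorbs at 350 nm and should accumulate, its stereocentre being racemic and labile through reversible ring opening.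

Step 7
Reactants: 11 [6-ethyl-3-methyl-2-[(2E)-7-methyl-3-[(pivaloyloxy)methyl]octa-2,6-dien-1-yl]-2H-pyran-2-yl]methyl pivalate
Product: 13 (1S,4S,7S)-3,5-dimethyl-7-(6-methylhepta-1,5-dien-2-yl)-4-[(pivaloyloxy)methyl]bicyclo[2.2.2]oct-5-en-2-one (C3 epimers; dienyl group syn to the C5=C6 bridge), via alkylidene-oxabicycle 12 (not isolated)
Conditions: Pd2(dba)3·CHCl3 (2.5 mol %), trans-N,N′-(cyclohexane-1,2-diyl)bis[2-(diphenylphosphino)benzamide] (7.5 mol %, used as whichever enantiomer delivers (1S,4S,7S)-13), toluene, 60 °C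
Reagents that add atoms: none
Why: Proposed new method: zerovalent palladium ionises the primary allylic pivalate to a π-allyl cation whose internal terminus C1′ is attacked by C2 of the electron-rich 2H-pyran dienol ether (bond C2–C1′), the bridged oxocarbenium ion loses H-10 to pivalate to give the alkylidene-oxabicycle 12, and the same catalyst then ionises the allylic bridging C5–O bond anti to oxygen so that the tethered enolate recloses through C10 onto C5 (bond C5–C10, a 1,3 O-to-C shift with net retention at C5). The closest known reaction types are the palladium-catalysed intramolecular allylic alkylation of neutral electron-rich π-nucleophiles (phenols, indoles, silyl enol ethers) for the first bond and the palladium-catalysed 1,3 oxygen-to-carbon shift of 2-alkylidene-5-vinyltetrahydrofurans to cyclopentanones for the second. The first closure is a 6-exo attack on the proximal allyl terminus that makes ring C2–C3=C4–C5–C2′–C1′ (the eight-membered alternative through the CH2 terminus is disfavoured); the second is an enolate C-alkylation that makes rings C1–C2–C3=C4–C5–C10 and C1–C2–C1′–C2′–C5–C10 at once, since attack at the other allyl terminus C3 would give a four-membered ring. C1′ is set by the chiral ligand through fast π–σ–π face exchange of the allyl unit (its CH2 terminus is unsubstituted), C2 and C5 follow from C1′ because the bridge can form on one pyran face only with the bulky dienyl group turned away from the O–C1(ethyl) bridge towards C3=C4, and the two pyran enantiomers interconvert through the open dienone 10 so that all material can funnel through the matched pathway (dynamic kinetic asymmetric transformation). C10 is formed as an epimer mixture and is fixed in step 8. The step needs C-alkylation at C2 and then at C5 to outrun diene-forming proton loss from the π-allyl intermediates, which the 1,4-disposition of nucleophile and electrophile across the six-membered ring should favour.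

Step 8
Reactants: 13 (1S,4S,7S)-3,5-dimethyl-7-(6-methylhepta-1,5-dien-2-yl)-4-[(pivaloyloxy)methyl]bicyclo[2.2.2]oct-5-en-2-one; 14 acrolein
Product: 15 3-[(1S,3R,4R,7S)-3,5-dimethyl-7-(6-methylhepta-1,5-dien-2-yl)-2-oxo-4-[(pivaloyloxy)methyl]bicyclo[2.2.2]oct-5-en-3-yl]propanal (the descriptor at C4 changes only through CIP priorities)
Conditions: KOt-Bu (10 mol %), acrolein (2 equiv), t-BuOH–THF, 0 °C
Reagents that add atoms: none
Why: Michael addition of the only possible enolate (C10; the other α-carbon C2 is a bridgehead and cannot enolise) from the open face between the keto bridge and the C3=C4 bridge, away from the inward hydrogens of the C1′–C2′ bridge, should set quaternary C10 with the new chain syn to C3=C4 and converge both C10 epimers.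

Step 9
Reactants: 15 3-[(1S,3R,4R,7S)-3,5-dimethyl-7-(6-methylhepta-1,5-dien-2-yl)-2-oxo-4-[(pivaloyloxy)methyl]bicyclo[2.2.2]oct-5-en-3-yl]propanal
Product: 16 (1S,3R,4R,7S)-4-(hydroxymethyl)-3-(3-hydroxypropyl)-3,5-dimethyl-7-(6-methylhepta-1,5-dien-2-yl)bicyclo[2.2.2]oct-5-en-2-ol (C2 epimers)
Conditions: LiAlH4, THF, 0 → 23 °C; aq. NaOH work-up
Reagents that add atoms: none
Why: Exhaustive hydride reduction of ketone, aldehyde and pivalate gives the triol; the new carbinol centre is an inconsequential mixture that is re-oxidised in step 10.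

Step 10
Reactants: 16 (1S,3R,4R,7S)-4-(hydroxymethyl)-3-(3-hydroxypropyl)-3,5-dimethyl-7-(6-methylhepta-1,5-dien-2-yl)bicyclo[2.2.2]oct-5-en-2-ol
Product: 17 (1S,3R,4R,7S)-3,5-dimethyl-7-(6-methylhepta-1,5-dien-2-yl)-2-oxo-3-(3-oxopropyl)bicyclo[2.2.2]oct-5-ene-4-carbaldehyde
Conditions: (COCl)2, DMSO, CH2Cl2, −78 °C; Et3N, −78 → 0 °C
Reagents that add atoms: none
Why: Swern oxidation activates all three alcohols as alkoxysulfonium salts before any carbonyl is released, which avoids lactol formation between the C1 hydroxyl and the C6 aldehyde and the over-oxidation that would follow.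

Step 11
Reactants: 17 (1S,3R,4R,7S)-3,5-dimethyl-7-(6-methylhepta-1,5-dien-2-yl)-2-oxo-3-(3-oxopropyl)bicyclo[2.2.2]oct-5-ene-4-carbaldehyde; 18 ethyl 2-(triphenyl-λ5-phosphanylidene)propanoate
Product: 19 ethyl (2E)-5-[(1S,3R,4R,7S)-4-formyl-3,5-dimethyl-7-(6-methylhepta-1,5-dien-2-yl)-2-oxobicyclo[2.2.2]oct-5-en-3-yl]-2-methylpent-2-enoate
Conditions: 18 (1.1 equiv), CH2Cl2, 0 → 23 °C
Reagents that add atoms: none
Why: Wittig olefination with the stabilised ylide should occur only at the unhindered chain aldehyde (the C6 aldehyde sits on a quaternary carbon next to a second quaternary centre) and give the (E)-trisubstituted enoate.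

Step 12
Reactants: 19 ethyl (2E)-5-[(1S,3R,4R,7S)-4-formyl-3,5-dimethyl-7-(6-methylhepta-1,5-dien-2-yl)-2-oxobicyclo[2.2.2]oct-5-en-3-yl]-2-methylpent-2-enoate
Product: 22 target keto lactone CNP0385704.1 (2S,5R,6S,7S,10R,11S,1′S in the numbering of the remarks), via hydroxy ester 20 (not isolated), via C11-epimeric lactone 21 (not isolated)
Conditions: SmI2 (2.5 equiv), t-BuOH (2 equiv), THF, −78 → 0 °C; then DBU, toluene, 80 °C
Reagents that add atoms: none
Why: SmI2 ketyl–olefin cyclisation (6-exo addition of the C6 ketyl radical to the enoate β-carbon C7) closes ring B through a chair in which C6–O and the C7 substituent are both equatorial, because the axial sites are blocked by the axial C10 methyl and by C4, giving the trans 6S,7S pair; lactonisation and base equilibration at C11 should then favour the 11S epimer with the methyl trans to C8 (the α-santonin-type arrangement).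

**Compound list**

1 | β-myrcene | CC(C)=CCCC(=C)C=C | starting material
2 | (2E)-4-chloro-2-(4-methylpent-3-en-1-yl)but-2-en-1-yl acetate | CC(=O)OC/C(CCC=C(C)C)=C/CCl | intermediate
3 | methyl acetoacetate | CC(=O)CC(=O)OC | starting material
4 | methyl (4E)-2-acetyl-5-(acetoxymethyl)-9-methyldeca-4,8-dienoate (racemic) | CC(=O)C(C(=O)OC)C/C=C(/COC(C)=O)CCC=C(C)C | intermediate
5 | methyl (2Z)-2-[(2E)-3-(acetoxymethyl)-7-methylocta-2,6-dien-1-yl]-3-[(trifluoromethylsulfonyl)oxy]but-2-enoate | C/C(OS(=O)(=O)C(F)(F)F)=C(\C/C=C(/COC(C)=O)CCC=C(C)C)C(=O)OC | intermediate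
6 | (2Z)-4-hydroxy-3-[(2E)-3-(hydroxymethyl)-7-methylocta-2,6-dien-1-yl]but-2-en-2-yl trifluoromethanesulfonate | C/C(OS(=O)(=O)C(F)(F)F)=C(\C/C=C(/CO)CCC=C(C)C)CO | intermediate
7 | (2Z)-4-(pivaloyloxy)-3-[(2E)-7-methyl-3-[(pivaloyloxy)methyl]octa-2,6-dien-1-yl]but-2-en-2-yl trifluoromethanesulfonate | C/C(OS(=O)(=O)C(F)(F)F)=C(\C/C=C(/COC(=O)C(C)(C)C)CCC=C(C)C)COC(=O)C(C)(C)C | intermediate
8 | ethyl vinyl ketone (pent-1-en-3-one) | C=CC(=O)CC | starting material
9 | (4E,6Z,9E)-6,14-dimethyl-7,10-bis[(pivaloyloxy)methyl]pentadeca-4,6,9,13-tetraen-3-one | CCC(=O)/C=C/C(C)=C(\COC(=O)C(C)(C)C)C/C=C(/COC(=O)C(C)(C)C)CCC=C(C)C | intermediate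
10 | (4Z,6Z,9E)-6,14-dimethyl-7,10-bis[(pivaloyloxy)methyl]pentadeca-4,6,9,13-tetraen-3-one | CCC(=O)/C=C\C(C)=C(/COC(=O)C(C)(C)C)C/C=C(/COC(=O)C(C)(C)C)CCC=C(C)C | intermediate
11 | [6-ethyl-3-methyl-2-[(2E)-7-methyl-3-[(pivaloyloxy)methyl]octa-2,6-dien-1-yl]-2H-pyran-2-yl]methyl pivalate (racemic, labile stereocentre) | CCC1=CC=C(C)C(COC(=O)C(C)(C)C)(C/C=C(/COC(=O)C(C)(C)C)CCC=C(C)C)O1 | intermediate
12 | [(1S,4S,8S)-3-ethylidene-6-methyl-8-(6-methylhepta-1,5-dien-2-yl)-2-oxabicyclo[2.2.2]oct-5-en-1-yl]methyl pivalate (ethylidene geometry open) | C=C(CCC=C(C)C)[C@H]1C[C@@]2(COC(=O)C(C)(C)C)C(C)=C[C@@H]1C(=CC)O2 | intermediate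
13 | (1S,4S,7S)-3,5-dimethyl-7-(6-methylhepta-1,5-dien-2-yl)-4-[(pivaloyloxy)methyl]bicyclo[2.2.2]oct-5-en-2-one (C3 epimers) | C=C(CCC=C(C)C)[C@H]1C[C@@]2(COC(=O)C(C)(C)C)C(C)=C[C@@H]1C(=O)C2C | intermediate
14 | acrolein | C=CC=O | starting material
15 | 3-[(1S,3R,4R,7S)-3,5-dimethyl-7-(6-methylhepta-1,5-dien-2-yl)-2-oxo-4-[(pivaloyloxy)methyl]bicyclo[2.2.2]oct-5-en-3-yl]propanal | C=C(CCC=C(C)C)[C@H]1C[C@@]2(COC(=O)C(C)(C)C)C(C)=C[C@@H]1C(=O)[C@]2(C)CCC=O | intermediate
16 | (1S,3R,4R,7S)-4-(hydroxymethyl)-3-(3-hydroxypropyl)-3,5-dimethyl-7-(6-methylhepta-1,5-dien-2-yl)bicyclo[2.2.2]oct-5-en-2-ol (C2 epimers) | C=C(CCC=C(C)C)[C@H]1C[C@@]2(CO)C(C)=C[C@@H]1C(O)[C@]2(C)CCCO | intermediate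
17 | (1S,3R,4R,7S)-3,5-dimethyl-7-(6-methylhepta-1,5-dien-2-yl)-2-oxo-3-(3-oxopropyl)bicyclo[2.2.2]oct-5-ene-4-carbaldehyde | C=C(CCC=C(C)C)[C@H]1C[C@@]2(C=O)C(C)=C[C@@H]1C(=O)[C@]2(C)CCC=O | intermediate
18 | ethyl 2-(triphenyl-λ5-phosphanylidene)propanoate | CCOC(=O)C(C)=P(c1ccccc1)(c1ccccc1)c1ccccc1 | starting material
19 | ethyl (2E)-5-[(1S,3R,4R,7S)-4-formyl-3,5-dimethyl-7-(6-methylhepta-1,5-dien-2-yl)-2-oxobicyclo[2.2.2]oct-5-en-3-yl]-2-methylpent-2-enoate | C=C(CCC=C(C)C)[C@H]1C[C@@]2(C=O)C(C)=C[C@@H]1C(=O)[C@]2(C)CC/C=C(\C)C(=O)OCC | intermediate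
20 | tricyclic hydroxy ester: ring B closed, 6S-hydroxy, 7S-[1-(ethoxycarbonyl)ethyl] (C11 epimers) | C=C(CCC=C(C)C)[C@H]1C[C@@]23C(C)=C[C@@H]1C(=O)[C@]2(C)CC[C@@H](C(C)C(=O)OCC)[C@@H]3O | intermediate
21 | trans-fused lactone as C11 epimer mixture | C=C(CCC=C(C)C)[C@H]1C[C@@]23C(C)=C[C@@H]1C(=O)[C@]2(C)CC[C@H]1C(C)C(=O)O[C@@H]13 | intermediate
22 | CNP0385704.1, (2S,5R,6S,7S,10R,11S,1′S) keto lactone | C=C(CCC=C(C)C)[C@H]1C[C@@]23C(C)=C[C@@H]1C(=O)[C@]2(C)CC[C@H]1[C@H](C)C(=O)O[C@@H]13 | target

**Step count and risks**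

Total step count: 12. Longest linear sequence: 12 steps (from myrcene).

Steps most likely to fail:

1. Step 7 (Proposed new method). The neutral dienol ether may be too weak a nucleophile for the π-allyl intermediate, proton loss to dienes may outrun C–C bond formation at either stage, and catalyst control of the absolute sense may be incomplete. Fallback with known reactions, setting out from 11 and returning at 13: soft enolisation with t-BuMe2SiOTf/Et3N traps the open dienone 10 as the (3Z)-2-silyloxytriene, silyl trienol ether F1. Heating in toluene (110 °C) closes C5–C10 by thermal disrotatory 6π-electrocyclisation to silyl dienol ether F2. Pd(PPh3)4 with CsF in THF then unmasks the dienolate and closes C2–C1′ by intramolecular Tsuji–Trost allylation at the α-carbon. This gives racemic 13, that is 13 together with its mirror image, enantiomer of 13 F3. The enantiomers would be separated by preparative chromatography on a chiral stationary phase, and (1S,4S,7S)-13 re-enters at step 8.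

2. Step 6. Photoisomerisation may stop at a photostationary mixture, or hydrogen shifts and cycloadditions of the excited dienone may consume material before it is drained into the pyran. Fallback setting out from 7 and returning at 11 (it also by-passes step 5): Sonogashira coupling of triflate 7 with commercial pent-1-yn-3-ol (PdCl2(PPh3)2, CuI, Et3N) gives enynol F4. MnO2 oxidation gives ynone F5. Semihydrogenation (H2, Pd/CaCO3 poisoned with Pb(OAc)2, quinoline) gives the (4Z)-dienone 10 directly, which closes to 11.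

3. Step 12. The hindered aldehyde may be reduced or coupled in pinacol fashion without ring closure, or the C1 ketone may be reduced competitively.

**Further compounds**

F1 | step 7 | (3Z)-silyl trienol ether of dienone 10 | CC=C(O[Si](C)(C)C(C)(C)C)/C=C\C(C)=C(/COC(=O)C(C)(C)C)C/C=C(/COC(=O)C(C)(C)C)CCC=C(C)C
F2 | step 7 | 2-silyloxycyclohexa-1,3-diene from 6π closure (racemic) | CC1C(O[Si](C)(C)C(C)(C)C)=CC=C(C)C1(COC(=O)C(C)(C)C)C/C=C(/COC(=O)C(C)(C)C)CCC=C(C)C
F3 | step 7 | (1R,4R,7R) enantiomer of 13 | C=C(CCC=C(C)C)[C@@H]1C[C@]2(COC(=O)C(C)(C)C)C(C)=C[C@H]1C(=O)C2C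
F4 | step 6 | (6Z,9E)-3-hydroxy-6,14-dimethyl-7,10-bis[(pivaloyloxy)methyl]pentadeca-6,9,13-trien-4-yne | CCC(O)C#C/C(C)=C(\COC(=O)C(C)(C)C)C/C=C(/COC(=O)C(C)(C)C)CCC=C(C)C
F5 | step 6 | (6Z,9E)-6,14-dimethyl-7,10-bis[(pivaloyloxy)methyl]pentadeca-6,9,13-trien-4-yn-3-one | CCC(=O)C#C/C(C)=C(\COC(=O)C(C)(C)C)C/C=C(/COC(=O)C(C)(C)C)CCC=C(C)C
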